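## Retrosynthetic overview

- Ring locants used below: C-1 quaternary (methyl, vinyl), C-2 CH2, C-3 acyloxy, C-4 acrylic acid, C-5 hydroxyl, C-6 hydroxypropenyl.
- The target comes from a bis-silyl acid, made by SeO2/Pinnick oxidation of the C-4 isopropenyl methyl; the C-5 alcohol comes from axial-selective reduction of a C-5 ketone.
- The only ring is closed at C-4–C-5 by a one-flask oxidation/carbonyl-ene/oxidation of an acyclic primary alcohol.
- The C-1–C-6 bond comes from an enantioselective Ireland–Claisen rearrangement of a triester assembled from three pieces of similar size: a C10 dienediol, a silyloxymethyl-butenoic acid and the silylated Roche acid chloride.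
- The three pieces come from a vinylogous aldol (sets C-3), an allylzinc carboxylation and the Roche ester, each in three steps.

TBS = tert-butyldimethylsilyl.

Assumption: the sense of induction of the two chiral controllers (step 2 and step 12) is as stated; if either proves opposite, its enantiomer is used and nothing else changes.

## Route

**Dienediol branch**

Step 1
Reactants: 1 methyl 3-methylbut-2-enoate
Product: 2 tert-butyl[(1-methoxy-3-methylbuta-1,3-dien-1-yl)oxy]dimethylsilane (E/Z mixture at the ketene acetal)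
Conditions: LiN(i-Pr)2, THF, −78 °C; TBSCl, DMPU, −78 → 25 °C
Reagents that add atoms: tert-butyl(chloro)dimethylsilane (TBSCl), CC(C)(C)[Si](C)(C)Cl
Why: Kinetic γ-deprotonation of the enoate and O-silylation of the extended enolate give the silyl dienol ether, with no stereocentre involved.

Step 2
Reactants: 2 tert-butyl[(1-methoxy-3-methylbuta-1,3-dien-1-yl)oxy]dimethylsilane; 3 3-methylbut-2-enal
Product: 4 methyl (2E,5S)-5-hydroxy-3,7-dimethylocta-2,6-dienoate
Conditions: SiCl4 (1.1 equiv), (S,S)-N,N′-bis[3,5-dihydro-3,5-dimethyl-4-oxido-4H-dinaphtho[2,1-d:1′,2′-f][1,3,2]diazaphosphepin-4-yl]-N,N′-dimethylpentane-1,5-diamine (5 mol %), i-Pr2NEt (10 mol %), CH2Cl2, −78 °C; aq. NaHCO3/KF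
Reagents that add atoms: none
Why: In this Lewis-base-activated SiCl4 vinylogous Mukaiyama aldol the dienolate attacks through its free γ-carbon in an open transition state (s-trans diene, hence the 2E enoate, any 2Z isomer lactonising and being removed), and the chiral phosphoramide-bound silicon cation shields one aldehyde face so that C-5 (ring C-3) is set as S.

Step 3
Reactants: 4 methyl (2E,5S)-5-hydroxy-3,7-dimethylocta-2,6-dienoate
Product: 5 (2E,5S)-3,7-dimethylocta-2,6-diene-1,5-diol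
Conditions: i-Bu2AlH (3.5 equiv), CH2Cl2, −78 → 0 °C; aq. KNaC4H4O6
Reagents that add atoms: none
Why: 1,2-Reduction of the conjugated ester by the aluminium hydride gives the allylic alcohol while the secondary hydroxyl rides through as its aluminium alkoxide, leaving the carbinol centre and the E alkene untouched.

**Butenoic acid branch**

Step 4
Reactants: 6 2-methylidenepropane-1,3-diol
Product: 7 2-{[(TBS)oxy]methyl}prop-2-en-1-ol
Conditions: NaH (1.0 equiv), THF, 0 °C; TBSCl (1.0 equiv), 0 → 25 °C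
Reagents that add atoms: tert-butyl(chloro)dimethylsilane (TBSCl), CC(C)(C)[Si](C)(C)Cl
Why: Silylation of the sparingly soluble monosodium alkoxide desymmetrises the diol to the mono-silyl ether.

Step 5
Reactants: 7 2-{[(TBS)oxy]methyl}prop-2-en-1-ol
Product: 8 {[2-(bromomethyl)prop-2-en-1-yl]oxy}(tert-butyl)dimethylsilane
Conditions: CBr4, PPh3, CH2Cl2, 0 °C
Reagents that add atoms: tetrabromomethane, BrC(Br)(Br)Br
Why: The Appel reaction converts the primary allylic alcohol into the bromide under neutral conditions that keep the silyl ether.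

Step 6
Reactants: 8 {[2-(bromomethyl)prop-2-en-1-yl]oxy}(tert-butyl)dimethylsilane
Product: 10 3-{[(TBS)oxy]methyl}but-3-enoic acid, via allylzinc bromide 9 (not isolated)
Conditions: Zn dust, LiCl, THF, 0 °C; then CO2 (1 atm), MgCl2, 25 °C; aq. citric acid
Reagents that add atoms: carbon dioxide, O=C=O
Why: Zinc insertion gives an allylzinc reagent whose two termini are equivalent, so its carboxylation delivers a single β,γ-unsaturated acid.

**Side-chain branch**

Step 7
Reactants: 11 methyl (2R)-3-hydroxy-2-methylpropanoate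
Product: 12 methyl (2R)-3-[(TBS)oxy]-2-methylpropanoate
Conditions: TBSCl, imidazole, CH2Cl2, 25 °C
Reagents that add atoms: tert-butyl(chloro)dimethylsilane (TBSCl), CC(C)(C)[Si](C)(C)Cl
Why: Standard imidazole-promoted silylation protects the primary alcohol without touching the α-stereocentre, which is taken from the chiral pool.

Step 8
Reactants: 12 methyl (2R)-3-[(TBS)oxy]-2-methylpropanoate
Product: 13 (2R)-3-[(TBS)oxy]-2-methylpropanoic acid
Conditions: LiOH·H2O, THF/MeOH/H2O, 0 → 25 °C; 1 M HCl to pH 4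
Reagents that add atoms: lithium hydroxide (LiOH), [Li+].[OH-]
Why: Mild saponification cleaves the methyl ester faster than it epimerises the α-centre or eliminates the β-silyloxy group.

Step 9
Reactants: 13 (2R)-3-[(TBS)oxy]-2-methylpropanoic acid
Product: 14 (2R)-3-[(TBS)oxy]-2-methylpropanoyl chloride
Conditions: 1-chloro-N,N,2-trimethylprop-1-en-1-amine, CH2Cl2, 0 → 25 °C
Reagents that add atoms: 1-chloro-N,N,2-trimethylprop-1-en-1-amine, CC(C)=C(Cl)N(C)C
Why: The α-chloroenamine makes the acid chloride under neutral conditions, so no HCl threatens the silyl ether and no base can form a ketene that would racemise the centre.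

**Union and endgame**

Step 10
Reactants: 5 (2E,5S)-3,7-dimethylocta-2,6-diene-1,5-diol; 10 3-{[(TBS)oxy]methyl}but-3-enoic acid
Product: 15 (2E,5S)-5-hydroxy-3,7-dimethylocta-2,6-dien-1-yl 3-{[(TBS)oxy]methyl}but-3-enoate
Conditions: PPh3, DIAD (1.0 equiv each), THF, 0 °C
Reagents that add atoms: none
Why: In this Mitsunobu esterification only the unhindered primary allylic hydroxyl is activated, and because the carboxylate acts as nucleophile the β,γ-unsaturated acid is never acyl-activated and cannot slip into conjugation.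

Step 11
Reactants: 15 (2E,5S)-5-hydroxy-3,7-dimethylocta-2,6-dien-1-yl 3-{[(TBS)oxy]methyl}but-3-enoate; 14 (2R)-3-[(TBS)oxy]-2-methylpropanoyl chloride
Product: 16 (2E,5S)-5-{[(2R)-3-[(TBS)oxy]-2-methylpropanoyl]oxy}-3,7-dimethylocta-2,6-dien-1-yl 3-{[(TBS)oxy]methyl}but-3-enoate
Conditions: pyridine, CH2Cl2, 0 → 25 °C
Reagents that add atoms: none
Why: Acylation of the secondary allylic alcohol with the acid chloride and a weak base installs the side chain with retention at both centres and without isomerising the but-3-enoate.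

Step 12
Reactants: 16 (2E,5S)-5-{[(2R)-3-[(TBS)oxy]-2-methylpropanoyl]oxy}-3,7-dimethylocta-2,6-dien-1-yl 3-{[(TBS)oxy]methyl}but-3-enoate
Product: 18 (2R,3S,5S)-2-{3-[(TBS)oxy]prop-1-en-2-yl}-5-{[(2R)-3-[(TBS)oxy]-2-methylpropanoyl]oxy}-3-ethenyl-3,7-dimethyloct-6-enoic acid, via boron ketene acetal 17 (not isolated)
Conditions: (4R,5R)-2-bromo-1,3-bis{[3,5-bis(trifluoromethyl)phenyl]sulfonyl}-4,5-diphenyl-1,3,2-diazaborolidine (1.3 equiv), Et3N, toluene–hexane, −78 °C, then −20 °C, 7 d; pH 7 buffer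
Reagents that add atoms: none
Why: Soft enolisation touches only the doubly activated CH2 and gives the E(O) boron ketene acetal, whose Ireland–Claisen rearrangement through a chair with the (E)-trisubstituted alkene fixes the relative configuration of the new quaternary and tertiary centres, while the C2-symmetric sulfonamide ligand on boron selects the face to give 2R,3S (ring C-6 and C-1) irrespective of the remote C-5 centre.

Step 13
Reactants: 18 (2R,3S,5S)-2-{3-[(TBS)oxy]prop-1-en-2-yl}-5-{[(2R)-3-[(TBS)oxy]-2-methylpropanoyl]oxy}-3-ethenyl-3,7-dimethyloct-6-enoic acid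
Product: 20 (4S,6S,7R)-6-ethenyl-8-hydroxy-2,6-dimethyl-7-{3-[(TBS)oxy]prop-1-en-2-yl}oct-2-en-4-yl (2R)-3-[(TBS)oxy]-2-methylpropanoate, via acyl imidazolide 19 (not isolated)
Conditions: 1,1′-carbonyldiimidazole, THF, 25 °C; then NaBH4, H2O, 0 °C
Reagents that add atoms: none
Why: Activation of the acid as its acyl imidazolide lets NaBH4 reduce it to the primary alcohol while the hindered side-chain ester, the alkenes and the silyl ethers are untouched and no stereocentre is affected.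

Step 14
Reactants: 20 (4S,6S,7R)-6-ethenyl-8-hydroxy-2,6-dimethyl-7-{3-[(TBS)oxy]prop-1-en-2-yl}oct-2-en-4-yl (2R)-3-[(TBS)oxy]-2-methylpropanoate
Product: 23 (1S,2R,4R,5S)-5-ethenyl-5-methyl-3-oxo-2-(prop-1-en-2-yl)-4-{3-[(TBS)oxy]prop-1-en-2-yl}cyclohexyl (2R)-3-[(TBS)oxy]-2-methylpropanoate, via aldehyde 21 (not isolated), via ene alcohol 22 (not isolated)
Conditions: [C5H5NH][CrO3Cl] (pyridinium chlorochromate, 3 equiv), Celite, CH2Cl2, 25 °C; crude product used at once
Reagents that add atoms: none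
Why: Oxidation to the aldehyde, acid-promoted intramolecular carbonyl-ene cyclisation onto the trisubstituted alkene and a second oxidation occur in one flask (the citronellol-to-isopulegone manifold), the chair-like ene transition state with the C-3 ester, the C-6 side chain and the forming isopropenyl group all equatorial setting C-4, while the C-5 carbinol centre is erased as the ketone.

Step 15
Reactants: 23 (1S,2R,4R,5S)-5-ethenyl-5-methyl-3-oxo-2-(prop-1-en-2-yl)-4-{3-[(TBS)oxy]prop-1-en-2-yl}cyclohexyl (2R)-3-[(TBS)oxy]-2-methylpropanoate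
Product: 24 (1S,2S,3S,4R,5S)-5-ethenyl-3-hydroxy-5-methyl-2-(prop-1-en-2-yl)-4-{3-[(TBS)oxy]prop-1-en-2-yl}cyclohexyl (2R)-3-[(TBS)oxy]-2-methylpropanoate
Conditions: LiBH(s-Bu)3, THF, −78 °C; then H2O
Reagents that add atoms: none
Why: The bulky trialkylborohydride attacks the ketone from the equatorial side (the axial path is also blocked by the axial C-1 methyl), giving the axial C-5 alcohol cis to both flanking groups as in the isopulegone-to-neoisopulegol reduction, and at −78 °C the ester is not reduced.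

Step 16
Reactants: 24 (1S,2S,3S,4R,5S)-5-ethenyl-3-hydroxy-5-methyl-2-(prop-1-en-2-yl)-4-{3-[(TBS)oxy]prop-1-en-2-yl}cyclohexyl (2R)-3-[(TBS)oxy]-2-methylpropanoate
Product: 25 (1S,2S,3S,4R,5S)-5-ethenyl-3-hydroxy-5-methyl-2-(3-oxoprop-1-en-2-yl)-4-{3-[(TBS)oxy]prop-1-en-2-yl}cyclohexyl (2R)-3-[(TBS)oxy]-2-methylpropanoate
Conditions: SeO2 (1.5 equiv), pyridine, 1,4-dioxane, 70 °C
Reagents that add atoms: selenium dioxide, O=[Se]=O
Why: Riley allylic oxidation (ene reaction, then [2,3]-shift) takes place at the only allylic methyl, on the most electron-rich 1,1-dialkyl alkene, the vinyl group having no allylic hydrogen and the other propenyl unit being deactivated by its allylic oxygen.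

Step 17
Reactants: 25 (1S,2S,3S,4R,5S)-5-ethenyl-3-hydroxy-5-methyl-2-(3-oxoprop-1-en-2-yl)-4-{3-[(TBS)oxy]prop-1-en-2-yl}cyclohexyl (2R)-3-[(TBS)oxy]-2-methylpropanoate
Product: 26 2-[(1S,2S,3R,4S,6S)-4-ethenyl-2-hydroxy-4-methyl-3-{3-[(TBS)oxy]prop-1-en-2-yl}-6-{[(2R)-3-[(TBS)oxy]-2-methylpropanoyl]oxy}cyclohexyl]prop-2-enoic acid
Conditions: NaClO2, NaH2PO4, 2-methylbut-2-ene, t-BuOH/H2O, 0 °C; extraction at pH 5
Reagents that add atoms: sodium chlorite (NaClO2), [Na+].[O-]Cl=O
Why: Pinnick oxidation converts the enal (free or as its hemiacetal with the C-5 hydroxyl) into the acrylic acid without touching alkenes, alcohols or stereocentres, the scavenger removing HOCl.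

Step 18
Reactants: 26 2-[(1S,2S,3R,4S,6S)-4-ethenyl-2-hydroxy-4-methyl-3-{3-[(TBS)oxy]prop-1-en-2-yl}-6-{[(2R)-3-[(TBS)oxy]-2-methylpropanoyl]oxy}cyclohexyl]prop-2-enoic acid
Product: 27 2-[(1S,2S,3R,4S,6S)-4-ethenyl-2-hydroxy-3-(3-hydroxyprop-1-en-2-yl)-6-{[(2R)-3-hydroxy-2-methylpropanoyl]oxy}-4-methylcyclohexyl]prop-2-enoic acid (CNP0462645.4)
Conditions: HF·pyridine, excess pyridine, THF, 0 → 25 °C; pH 7 phosphate buffer work-up
Reagents that add atoms: none
Why: Buffered fluoride desilylation frees both primary alcohols without ester migration (the C-3 ester and the C-5 hydroxyl are trans-1,3), and the near-neutral work-up avoids closure of the cis γ-lactone.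

## Compound list

1 | methyl 3-methylbut-2-enoate | COC(=O)C=C(C)C | starting material
2 | tert-butyl[(1-methoxy-3-methylbuta-1,3-dien-1-yl)oxy]dimethylsilane (E/Z mixture at the ketene acetal) | COC(O[Si](C)(C)C(C)(C)C)=CC(C)=C | intermediate
3 | 3-methylbut-2-enal | CC(C)=CC=O | starting material
4 | methyl (2E,5S)-5-hydroxy-3,7-dimethylocta-2,6-dienoate | COC(=O)/C=C(\C)C[C@H](O)C=C(C)C | intermediate
5 | (2E,5S)-3,7-dimethylocta-2,6-diene-1,5-diol | OC/C=C(\C)C[C@H](O)C=C(C)C | intermediate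
6 | 2-methylidenepropane-1,3-diol | C=C(CO)CO | starting material
7 | 2-{[(TBS)oxy]methyl}prop-2-en-1-ol | C=C(CO)CO[Si](C)(C)C(C)(C)C | intermediate
8 | {[2-(bromomethyl)prop-2-en-1-yl]oxy}(tert-butyl)dimethylsilane | C=C(CBr)CO[Si](C)(C)C(C)(C)C | intermediate
9 | bromo[2-({[tert-butyl(dimethyl)silyl]oxy}methyl)prop-2-en-1-yl]zinc (allylzinc bromide, not isolated) | C=C(C[Zn]Br)CO[Si](C)(C)C(C)(C)C | intermediate
10 | 3-{[(TBS)oxy]methyl}but-3-enoic acid | C=C(CC(=O)O)CO[Si](C)(C)C(C)(C)C | intermediate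
11 | methyl (2R)-3-hydroxy-2-methylpropanoate | COC(=O)[C@H](C)CO | starting material
12 | methyl (2R)-3-[(TBS)oxy]-2-methylpropanoate | COC(=O)[C@H](C)CO[Si](C)(C)C(C)(C)C | intermediate
13 | (2R)-3-[(TBS)oxy]-2-methylpropanoic acid | OC(=O)[C@H](C)CO[Si](C)(C)C(C)(C)C | intermediate
14 | (2R)-3-[(TBS)oxy]-2-methylpropanoyl chloride | ClC(=O)[C@H](C)CO[Si](C)(C)C(C)(C)C | intermediate
15 | (2E,5S)-5-hydroxy-3,7-dimethylocta-2,6-dien-1-yl 3-{[(TBS)oxy]methyl}but-3-enoate | C=C(CO[Si](C)(C)C(C)(C)C)CC(=O)OC/C=C(\C)C[C@H](O)C=C(C)C | intermediate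
16 | (2E,5S)-5-{[(2R)-3-[(TBS)oxy]-2-methylpropanoyl]oxy}-3,7-dimethylocta-2,6-dien-1-yl 3-{[(TBS)oxy]methyl}but-3-enoate | C=C(CO[Si](C)(C)C(C)(C)C)CC(=O)OC/C=C(\C)C[C@H](OC(=O)[C@H](C)CO[Si](C)(C)C(C)(C)C)C=C(C)C | intermediate
17 | E(O) boron ketene acetal of 16 carrying the (4R,5R)-1,3-bis{[3,5-bis(trifluoromethyl)phenyl]sulfonyl}-4,5-diphenyl-1,3,2-diazaborolidin-2-yl group (not isolated) | C=C(CO[Si](C)(C)C(C)(C)C)/C=C(/OB1N(S(=O)(=O)c2cc(C(F)(F)F)cc(C(F)(F)F)c2)[C@H](c2ccccc2)[C@@H](c2ccccc2)N1S(=O)(=O)c1cc(C(F)(F)F)cc(C(F)(F)F)c1)OC/C=C(\C)C[C@H](OC(=O)[C@H](C)CO[Si](C)(C)C(C)(C)C)C=C(C)C | intermediate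
18 | (2R,3S,5S)-2-{3-[(TBS)oxy]prop-1-en-2-yl}-5-{[(2R)-3-[(TBS)oxy]-2-methylpropanoyl]oxy}-3-ethenyl-3,7-dimethyloct-6-enoic acid | C=C[C@](C)(C[C@H](OC(=O)[C@H](C)CO[Si](C)(C)C(C)(C)C)C=C(C)C)[C@@H](C(=O)O)C(=C)CO[Si](C)(C)C(C)(C)C | intermediate
19 | 1-acylimidazole of acid 18 (not isolated) | C=C[C@](C)(C[C@H](OC(=O)[C@H](C)CO[Si](C)(C)C(C)(C)C)C=C(C)C)[C@@H](C(=O)n1ccnc1)C(=C)CO[Si](C)(C)C(C)(C)C | intermediate
20 | (4S,6S,7R)-6-ethenyl-8-hydroxy-2,6-dimethyl-7-{3-[(TBS)oxy]prop-1-en-2-yl}oct-2-en-4-yl (2R)-3-[(TBS)oxy]-2-methylpropanoate | C=C[C@](C)(C[C@H](OC(=O)[C@H](C)CO[Si](C)(C)C(C)(C)C)C=C(C)C)[C@@H](CO)C(=C)CO[Si](C)(C)C(C)(C)C | intermediate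
21 | (4S,6S,7R)-6-ethenyl-2,6-dimethyl-8-oxo-7-{3-[(TBS)oxy]prop-1-en-2-yl}oct-2-en-4-yl (2R)-3-[(TBS)oxy]-2-methylpropanoate (aldehyde, not isolated) | C=C[C@](C)(C[C@H](OC(=O)[C@H](C)CO[Si](C)(C)C(C)(C)C)C=C(C)C)[C@@H](C=O)C(=C)CO[Si](C)(C)C(C)(C)C | intermediate
22 | (1S,2S,3R,4R,5S)-5-ethenyl-3-hydroxy-5-methyl-2-(prop-1-en-2-yl)-4-{3-[(TBS)oxy]prop-1-en-2-yl}cyclohexyl (2R)-3-[(TBS)oxy]-2-methylpropanoate (equatorial ene alcohol, not isolated) | C=C[C@]1(C)C[C@H](OC(=O)[C@H](C)CO[Si](C)(C)C(C)(C)C)[C@@H](C(=C)C)[C@H](O)[C@H]1C(=C)CO[Si](C)(C)C(C)(C)C | intermediate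
23 | (1S,2R,4R,5S)-5-ethenyl-5-methyl-3-oxo-2-(prop-1-en-2-yl)-4-{3-[(TBS)oxy]prop-1-en-2-yl}cyclohexyl (2R)-3-[(TBS)oxy]-2-methylpropanoate | C=C[C@]1(C)C[C@H](OC(=O)[C@H](C)CO[Si](C)(C)C(C)(C)C)[C@@H](C(=C)C)C(=O)[C@H]1C(=C)CO[Si](C)(C)C(C)(C)C | intermediate
24 | (1S,2S,3S,4R,5S)-5-ethenyl-3-hydroxy-5-methyl-2-(prop-1-en-2-yl)-4-{3-[(TBS)oxy]prop-1-en-2-yl}cyclohexyl (2R)-3-[(TBS)oxy]-2-methylpropanoate | C=C[C@]1(C)C[C@H](OC(=O)[C@H](C)CO[Si](C)(C)C(C)(C)C)[C@@H](C(=C)C)[C@@H](O)[C@H]1C(=C)CO[Si](C)(C)C(C)(C)C | intermediate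
25 | (1S,2S,3S,4R,5S)-5-ethenyl-3-hydroxy-5-methyl-2-(3-oxoprop-1-en-2-yl)-4-{3-[(TBS)oxy]prop-1-en-2-yl}cyclohexyl (2R)-3-[(TBS)oxy]-2-methylpropanoate | C=C[C@]1(C)C[C@H](OC(=O)[C@H](C)CO[Si](C)(C)C(C)(C)C)[C@@H](C(=C)C=O)[C@@H](O)[C@H]1C(=C)CO[Si](C)(C)C(C)(C)C | intermediate
26 | 2-[(1S,2S,3R,4S,6S)-4-ethenyl-2-hydroxy-4-methyl-3-{3-[(TBS)oxy]prop-1-en-2-yl}-6-{[(2R)-3-[(TBS)oxy]-2-methylpropanoyl]oxy}cyclohexyl]prop-2-enoic acid | C=C[C@]1(C)C[C@H](OC(=O)[C@H](C)CO[Si](C)(C)C(C)(C)C)[C@@H](C(=C)C(=O)O)[C@@H](O)[C@H]1C(=C)CO[Si](C)(C)C(C)(C)C | intermediate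
27 | 2-[(1S,2S,3R,4S,6S)-4-ethenyl-2-hydroxy-3-(3-hydroxyprop-1-en-2-yl)-6-{[(2R)-3-hydroxy-2-methylpropanoyl]oxy}-4-methylcyclohexyl]prop-2-enoic acid | C=C[C@]1(C)C[C@H](OC(=O)[C@H](C)CO)[C@@H](C(=C)C(=O)O)[C@@H](O)[C@H]1C(=C)CO | target

## Step count and risks

Total step count: 18.
Longest linear sequence: 12 steps (steps 1–3 or 4–6, then 10–18).

**Step 12 (boron-mediated enantioselective Ireland–Claisen on a triester).** The risks are incomplete chemoselectivity of enolisation, slow rearrangement to the quaternary centre and uncertain face selection. The fallback sets out from 16 and comes back at 18, trading reagent control for separation. Compound 16 is deprotonated with LiN(i-Pr)2 (1.05 equiv) in THF at −78 °C in the presence of Me3SiCl/Et3N to give the silyl ketene acetal F1, which rearranges through the same chair on warming to 25 °C. Mild acidic work-up frees acid 18 together with its (2S,3R,5S)-diastereomeric acid F2. Because C-5 and the side-chain centre are already fixed, the two are diastereomers and are separated by chromatography; F2 is discarded (at most half the material is kept).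

**Step 14 (one-flask oxidation/carbonyl-ene/oxidation).** The allylic ester next to the reacting alkene lowers its nucleophilicity and could ionise, the C-4 configuration rests on the all-equatorial chair, and ketone 23 is a β-acyloxy ketone prone to elimination. The fallback sets out from 18 and comes back at 23, forming the C-4–C-5 bond at the acyl oxidation level instead. Acid 18 is converted with 1-chloro-N,N,2-trimethylprop-1-en-1-amine into the acid chloride F3. SnCl4 in CH2Cl2 at −78 °C then triggers cation–olefin acylation: the acylium ion attacks the CH end of the trisubstituted alkene and the tertiary cation loses a methyl proton, giving the β,γ-unsaturated ketone 23 directly, without passing through 20, 21 or 22.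

**Step 16 (site-selective SeO2 oxidation).** Over-oxidation, attack on the second propenyl unit and loss of silyl groups in hot selenous acid are possible. The fallback sets out from 24 and comes back at 25, replacing C–H oxidation by epoxide chemistry. 3-Chloroperbenzoic acid with NaHCO3 in CH2Cl2 at 0 °C epoxidises the most electron-rich 1,1-dialkyl alkene to the epoxide F4 (mixture at the oxirane carbon). Et2Al(NC9H18) (diethylaluminium 2,2,6,6-tetramethylpiperidide, 3 equiv) in toluene at 0 °C removes a methyl proton and opens the oxirane to the allylic alcohol F5. MnO2 in CH2Cl2 oxidises only this free allylic alcohol to enal 25.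

## Further compounds

F1 | step 12 | trimethylsilyl E(O) ketene acetal of 16 | C=C(CO[Si](C)(C)C(C)(C)C)/C=C(/O[Si](C)(C)C)OC/C=C(\C)C[C@H](OC(=O)[C@H](C)CO[Si](C)(C)C(C)(C)C)C=C(C)C
F2 | step 12 | (2S,3R,5S)-2-{3-[(TBS)oxy]prop-1-en-2-yl}-5-{[(2R)-3-[(TBS)oxy]-2-methylpropanoyl]oxy}-3-ethenyl-3,7-dimethyloct-6-enoic acid | C=C[C@@](C)(C[C@H](OC(=O)[C@H](C)CO[Si](C)(C)C(C)(C)C)C=C(C)C)[C@H](C(=O)O)C(=C)CO[Si](C)(C)C(C)(C)C
F3 | step 14 | acid chloride of 18 | C=C[C@](C)(C[C@H](OC(=O)[C@H](C)CO[Si](C)(C)C(C)(C)C)C=C(C)C)[C@@H](C(=O)Cl)C(=C)CO[Si](C)(C)C(C)(C)C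
F4 | step 16 | (1S,2S,3S,4R,5S)-5-ethenyl-3-hydroxy-5-methyl-2-(2-methyloxiran-2-yl)-4-{3-[(TBS)oxy]prop-1-en-2-yl}cyclohexyl (2R)-3-[(TBS)oxy]-2-methylpropanoate (mixture at the oxirane carbon) | C=C[C@]1(C)C[C@H](OC(=O)[C@H](C)CO[Si](C)(C)C(C)(C)C)[C@@H](C2(C)CO2)[C@@H](O)[C@H]1C(=C)CO[Si](C)(C)C(C)(C)C
F5 | step 16 | (1S,2S,3S,4R,5S)-5-ethenyl-3-hydroxy-2-(3-hydroxyprop-1-en-2-yl)-5-methyl-4-{3-[(TBS)oxy]prop-1-en-2-yl}cyclohexyl (2R)-3-[(TBS)oxy]-2-methylpropanoate | C=C[C@]1(C)C[C@H](OC(=O)[C@H](C)CO[Si](C)(C)C(C)(C)C)[C@@H](C(=C)CO)[C@@H](O)[C@H]1C(=C)CO[Si](C)(C)C(C)(C)C
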